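**Retrosynthetic overview**

- The target (flavanone numbering: O1, C2, C3, C4, C4a, C5–C8, C8a) is reached from its hexa-O-benzyl ether by one neutral hydrogenolysis.
- Structural feature used: C2, which carries the phenyl ring and is bonded to O1, is the benzylic carbon of a benzyl ether on the C8a oxygen of ring A. C3 is the single carbon between C2 and the C4 carbonyl. Ring C is therefore an ortho O-benzyl group plus a one-carbon carbene on the acyl carbon, and C2–C3 is made by carbenoid insertion into the benzylic C–H bond.
- The diazomethyl ketone comes from the corresponding methyl ketone by detrifluoroacetylative diazo transfer.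
- The methyl ketone comes from 2,4,6-trihydroxyacetophenone by double Friedel–Crafts benzylation at its two free ring positions with 2,3-bis(benzyloxy)benzyl alcohol, followed by tri-O-benzylation. All phenol protection is benzyl, so the catechol ethers survive the acid step and fall in the final hydrogenolysis.
- Ring order: ring A, ring B (the phenyl of a benzyl ether) and both catechol rings are bought; ring C is the only ring formed (step 6).

Key step: step 6

Assumption: the enantiomer of Rh2(PTTL)4 that delivers the (2S) flavanone is identified in a first screen, and the route is written for it.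

**Route**

Step 1
Reactants: 1 2,3-dihydroxybenzaldehyde; 2 benzyl bromide
Product: 3 2,3-bis(benzyloxy)benzaldehyde
Conditions: BnBr (2.3 equiv), K2CO3, DMF, 60 °C, under N2
Reagents that add atoms: benzyl bromide (compound 2), BrCc1ccccc1
Why: Williamson ether synthesis, in which both catechol phenoxides are alkylated by the primary benzylic bromide in a polar aprotic solvent while the aldehyde is inert to carbonate.

Step 2
Reactants: 3 2,3-bis(benzyloxy)benzaldehyde
Product: 4 [2,3-bis(benzyloxy)phenyl]methanol
Conditions: NaBH4, MeOH–THF, 0 °C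
Reagents that add atoms: none
Why: Borohydride reduction of the aryl aldehyde to the primary benzylic alcohol, which leaves the benzyl ethers untouched.

Step 3
Reactants: 5 2,4,6-trihydroxyacetophenone; 4 [2,3-bis(benzyloxy)phenyl]methanol (2.3 equiv)
Product: 6 1-{3,5-bis[2,3-bis(benzyloxy)benzyl]-2,4,6-trihydroxyphenyl}ethan-1-one
Conditions: Sc(OTf)3 (10 mol%), MeNO2–1,4-dioxane, 60 °C, slow addition of 4
Reagents that add atoms: none
Why: Lewis-acid-catalysed Friedel–Crafts benzylation, in which the ortho-alkoxy-stabilised benzylic cation from 4 is captured at C3 and C5 of the phloroglucinol ring, the only free and by far the most nucleophilic arene positions present, so that the reaction should stop at the bis-adduct and, with no base present, cannot go on to dearomatising geminal alkylation.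

Step 4
Reactants: 6 1-{3,5-bis[2,3-bis(benzyloxy)benzyl]-2,4,6-trihydroxyphenyl}ethan-1-one; 2 benzyl bromide
Product: 7 1-{2,4,6-tris(benzyloxy)-3,5-bis[2,3-bis(benzyloxy)benzyl]phenyl}ethan-1-one
Conditions: BnBr (4.5 equiv), K2CO3, Bu4NI (cat.), degassed DMF, 70 °C, under Ar
Reagents that add atoms: benzyl bromide (compound 2), BrCc1ccccc1
Why: Williamson O-benzylation of the three phenols, where the potassium phenoxide in DMF with every ring carbon already substituted should react through oxygen and not by dearomatising C-alkylation, and heat with iodide catalysis drives the two hydrogen-bonded ortho hydroxyls to completion.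

Step 5
Reactants: 7 1-{2,4,6-tris(benzyloxy)-3,5-bis[2,3-bis(benzyloxy)benzyl]phenyl}ethan-1-one
Product: 9 2-diazo-1-{2,4,6-tris(benzyloxy)-3,5-bis[2,3-bis(benzyloxy)benzyl]phenyl}ethan-1-one, via trifluoroacetyl diketone 8 (not isolated)
Conditions: LiN(SiMe3)2, THF, −78 °C; CF3CO2CH2CF3, −78 °C; 5% aq HCl work-up; then MsN3, Et3N, H2O, MeCN, rt
Reagents that add atoms: methanesulfonyl azide, CS(=O)(=O)N=[N+]=[N-] (supplies the two diazo nitrogens); 2,2,2-trifluoroethyl trifluoroacetate, O=C(OCC(F)(F)F)C(F)(F)F (its CF3CO group is carried only in 8 and is lost again)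
Why: Detrifluoroacetylative (Regitz-type) diazo transfer, in which the lithium enolate of the methyl ketone, the only enolisable site, undergoes Claisen trifluoroacetylation to an activated 1,3-diketone that accepts the diazo group from the sulfonyl azide and then sheds the trifluoroacetyl group, a sequence suited to hindered aryl methyl ketones and inert to the ethers.

Step 6
Reactants: 9 2-diazo-1-{2,4,6-tris(benzyloxy)-3,5-bis[2,3-bis(benzyloxy)benzyl]phenyl}ethan-1-one
Product: 10 (2S)-5,7-bis(benzyloxy)-6,8-bis[2,3-bis(benzyloxy)benzyl]-2-phenyl-2,3-dihydro-4H-chromen-4-one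
Conditions: Rh2(PTTL)4 (dirhodium tetrakis[N-phthaloyl-tert-leucinate], 2 mol%; the enantiomer that gives (2S)-10), toluene, 4 Å MS, slow addition of 9, −20 °C to rt
Reagents that add atoms: none
Why: The diazoketone loses N2 on the dirhodium carboxylate (divalent rhodium) to give an electrophilic rhodium carbenoid at the future C3, which inserts through a concerted, hydride-transfer-like three-centre transition state into a benzylic C–H bond of an ortho benzyloxy group and so forms the C2–C3 bond. The closest known reaction type is the rhodium-carbenoid intramolecular C–H insertion of 2-alkoxyaryl diazoketones to chroman-4-ones. Ring C closes as a six-membered ring by 1,6-insertion (C3, C4, C4a, C8a, O1, C2), because the atom at the usual 1,5 position is the ether oxygen, which carries no hydrogen. The C2 stereocentre is set by the catalyst, whose four N-phthaloyl-tert-leucinate ligands form a chiral pocket that selects one of the two enantiotopic benzylic hydrogens; the two ortho benzyloxy groups are interchanged by the local twofold axis of ring A, so insertion into either gives the same enantiomer and the other remains as the C5 protecting group. The step needs chemoselectivity for C–H insertion over attack on the ether oxygen (oxonium ylide, then 1,2-benzyl shift to a 2-benzylbenzofuran-3-one), over carbene dimerisation and over arene cyclopropanation. The substrate favours insertion because the targeted C–H bond is doubly activated (α-oxygen and phenyl) and is held beside the carbenoid by the flanking substituents, which twist both the acyl group and the OCH2Ph group out of the ring A plane, while every other C–H bond is geometrically out of reach; slow addition at low concentration suppresses dimerisation.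

Step 7
Reactants: 10 (2S)-5,7-bis(benzyloxy)-6,8-bis[2,3-bis(benzyloxy)benzyl]-2-phenyl-2,3-dihydro-4H-chromen-4-one
Product: 11 (2S)-6,8-bis(2,3-dihydroxybenzyl)-5,7-dihydroxy-2-phenyl-2,3-dihydro-4H-chromen-4-one (CNP0059702.1)
Conditions: H2 (1 atm), 10% Pd/C, EtOAc–MeOH, rt, stopped after uptake of 6 equiv H2; work-up under Ar
Reagents that add atoms: none
Why: Catalytic hydrogenolysis of the six aryl benzyl ethers under neutral conditions, in which the cyclic C2–O1 benzylic ether, the diarylmethane links and the aryl ketone react much more slowly, and the absence of acid or base avoids ring opening to the chalcone, so C2 should keep its configuration.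

**Compound list**

1 | 2,3-dihydroxybenzaldehyde | O=Cc1cccc(O)c1O | starting material
2 | benzyl bromide | BrCc1ccccc1 | starting material
3 | 2,3-bis(benzyloxy)benzaldehyde | O=Cc1cccc(OCc2ccccc2)c1OCc1ccccc1 | intermediate
4 | [2,3-bis(benzyloxy)phenyl]methanol | OCc1cccc(OCc2ccccc2)c1OCc1ccccc1 | intermediate
5 | 2,4,6-trihydroxyacetophenone | CC(=O)c1c(O)cc(O)cc1O | starting material
6 | 1-{3,5-bis[2,3-bis(benzyloxy)benzyl]-2,4,6-trihydroxyphenyl}ethan-1-one | CC(=O)c1c(O)c(Cc2cccc(OCc3ccccc3)c2OCc2ccccc2)c(O)c(Cc2cccc(OCc3ccccc3)c2OCc2ccccc2)c1O | intermediate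
7 | 1-{2,4,6-tris(benzyloxy)-3,5-bis[2,3-bis(benzyloxy)benzyl]phenyl}ethan-1-one | CC(=O)c1c(OCc2ccccc2)c(Cc2cccc(OCc3ccccc3)c2OCc2ccccc2)c(OCc2ccccc2)c(Cc2cccc(OCc3ccccc3)c2OCc2ccccc2)c1OCc1ccccc1 | intermediate
8 | 4,4,4-trifluoro-1-{2,4,6-tris(benzyloxy)-3,5-bis[2,3-bis(benzyloxy)benzyl]phenyl}butane-1,3-dione | O=C(CC(=O)C(F)(F)F)c1c(OCc2ccccc2)c(Cc2cccc(OCc3ccccc3)c2OCc2ccccc2)c(OCc2ccccc2)c(Cc2cccc(OCc3ccccc3)c2OCc2ccccc2)c1OCc1ccccc1 | intermediate (not isolated)
9 | 2-diazo-1-{2,4,6-tris(benzyloxy)-3,5-bis[2,3-bis(benzyloxy)benzyl]phenyl}ethan-1-one | [N-]=[N+]=CC(=O)c1c(OCc2ccccc2)c(Cc2cccc(OCc3ccccc3)c2OCc2ccccc2)c(OCc2ccccc2)c(Cc2cccc(OCc3ccccc3)c2OCc2ccccc2)c1OCc1ccccc1 | intermediate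
10 | (2S)-5,7-bis(benzyloxy)-6,8-bis[2,3-bis(benzyloxy)benzyl]-2-phenyl-2,3-dihydro-4H-chromen-4-one | O=C1C[C@@H](c2ccccc2)Oc2c(Cc3cccc(OCc4ccccc4)c3OCc3ccccc3)c(OCc3ccccc3)c(Cc3cccc(OCc4ccccc4)c3OCc3ccccc3)c(OCc3ccccc3)c21 | intermediate
11 | (2S)-6,8-bis(2,3-dihydroxybenzyl)-5,7-dihydroxy-2-phenyl-2,3-dihydro-4H-chromen-4-one | O=C1C[C@@H](c2ccccc2)Oc2c(Cc3cccc(O)c3O)c(O)c(Cc3cccc(O)c3O)c(O)c21 | target

**Step count and risks**

Total steps: 7. Longest linear sequence: 7 (steps 1 to 7 from compound 1; compound 5 enters at step 3).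

Steps most likely to fail:

1. Step 6. The carbenoid may be diverted to the ether oxygen (oxonium ylide and 1,2-benzyl shift) or dimerise, and discrimination between the two enantiotopic benzylic hydrogens may be poor. The fallback sets out from 6 and returns at 10, building ring C by conjugate arylation of a chromone. Compound 6 is benzylated with only two equivalents of 2 (K2CO3, acetone, reflux), which leaves the hydrogen-bonded ortho hydroxyl free and should give 1-{2,4-bis(benzyloxy)-3,5-bis[2,3-bis(benzyloxy)benzyl]-6-hydroxyphenyl}ethan-1-one F1. Condensation with N,N-dimethylformamide dimethyl acetal (toluene, 100 °C) gives the enaminone (E)-1-{2,4-bis(benzyloxy)-3,5-bis[2,3-bis(benzyloxy)benzyl]-6-hydroxyphenyl}-3-(dimethylamino)prop-2-en-1-one F2. Treatment with HCl in CH2Cl2 closes the pyranone with loss of dimethylamine to the chromone 5,7-bis(benzyloxy)-6,8-bis[2,3-bis(benzyloxy)benzyl]-4H-chromen-4-one F3. Enantioselective conjugate addition of phenylboronic acid to F3 would then give 10, with the C2 configuration set by the ligand on palladium (Pd(OCOCF3)2, 4-tert-butyl-2-(pyridin-2-yl)-4,5-dihydrooxazole in the enantiomer that gives the 2S product, NH4PF6, H2O, ClCH2CH2Cl, 60 °C).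

2. Step 3. Ionisation of the benzylic alcohol may be sluggish, the alcohol may self-condense, the reaction may stall at the mono-adduct, or acid may cause benzyl ether migration. The fallback sets out from 5 and 4 and returns at 7, so it also bypasses step 4; it replaces the electrophilic benzylation by a double Negishi coupling. Compound 5 is tri-O-benzylated (2, K2CO3, DMF, 80 °C) to 1-[2,4,6-tris(benzyloxy)phenyl]ethan-1-one F4. Bromination at both free ring positions (N-bromosuccinimide, MeCN, 0 °C to rt) gives 1-[2,4,6-tris(benzyloxy)-3,5-dibromophenyl]ethan-1-one F5. Alcohol 4 is converted with SOCl2 (CH2Cl2, 0 °C) into 1,2-bis(benzyloxy)-3-(chloromethyl)benzene F6. Zinc insertion (Zn dust, LiCl, THF, rt) gives [2,3-bis(benzyloxy)benzyl]zinc chloride F7. Coupling of F7 (2.5 equiv) with F5 (Pd(OAc)2, SPhos, THF, 50 °C) should give 7.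

3. Step 4. The ambident phenoxide may be alkylated at carbon with dearomatisation, the doubly flanked hydrogen-bonded hydroxyls may be etherified incompletely, and the electron-rich phenoxide may be oxidised by air. The fallback sets out from 6 and returns at 7, replacing phenoxide alkylation by a Mitsunobu etherification (benzyl alcohol, PPh3, diisopropyl azodicarboxylate, THF, 0 °C to rt). In this reaction the neutral phenol is coupled with the phosphonium-activated alcohol and carbon alkylation is not expected. New compounds on this path: none F0.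

**Further compounds**

F1 | step 6 | 1-{2,4-bis(benzyloxy)-3,5-bis[2,3-bis(benzyloxy)benzyl]-6-hydroxyphenyl}ethan-1-one | CC(=O)c1c(O)c(Cc2cccc(OCc3ccccc3)c2OCc2ccccc2)c(OCc2ccccc2)c(Cc2cccc(OCc3ccccc3)c2OCc2ccccc2)c1OCc1ccccc1
F2 | step 6 | (E)-1-{2,4-bis(benzyloxy)-3,5-bis[2,3-bis(benzyloxy)benzyl]-6-hydroxyphenyl}-3-(dimethylamino)prop-2-en-1-one | CN(C)/C=C/C(=O)c1c(O)c(Cc2cccc(OCc3ccccc3)c2OCc2ccccc2)c(OCc2ccccc2)c(Cc2cccc(OCc3ccccc3)c2OCc2ccccc2)c1OCc1ccccc1
F3 | step 6 | 5,7-bis(benzyloxy)-6,8-bis[2,3-bis(benzyloxy)benzyl]-4H-chromen-4-one | O=c1ccoc2c(Cc3cccc(OCc4ccccc4)c3OCc3ccccc3)c(OCc3ccccc3)c(Cc3cccc(OCc4ccccc4)c3OCc3ccccc3)c(OCc3ccccc3)c12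
F4 | step 3 | 1-[2,4,6-tris(benzyloxy)phenyl]ethan-1-one | CC(=O)c1c(OCc2ccccc2)cc(OCc2ccccc2)cc1OCc1ccccc1
F5 | step 3 | 1-[2,4,6-tris(benzyloxy)-3,5-dibromophenyl]ethan-1-one | CC(=O)c1c(OCc2ccccc2)c(Br)c(OCc2ccccc2)c(Br)c1OCc1ccccc1
F6 | step 3 | 1,2-bis(benzyloxy)-3-(chloromethyl)benzene | ClCc1cccc(OCc2ccccc2)c1OCc1ccccc1
F7 | step 3 | [2,3-bis(benzyloxy)benzyl]zinc chloride | Cl[Zn]Cc1cccc(OCc2ccccc2)c1OCc1ccccc1
F0 | step 4 | none | none
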